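The quaternary ring carbon C1′ lies β to C3′ (the CHCH3 carbon) across the methylene-bearing C2′ of the cyclohexane, the pattern of a 3,3-disubstituted cyclohexanone. The complete chromene half, as its 2-vinyl compound with a bromine masking the C5 hydroxyl, is therefore joined to 3-methylcyclohex-2-enone: hydrozirconation of the vinyl group and ligand-controlled copper-catalysed conjugate addition form the C1′–CH2 bond and the quaternary centre, and the enolate is aminomethylated at C2′ in the same flask. The carbonyl carbon later becomes C3′ through allylic transposition and a second ligand-controlled copper SN2′ methylation that also unveils the exocyclic methylene. The chromene centre stems from a palladium-catalysed asymmetric O-allylation.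

Key step: step 6

Remark 1: primed locants denote the cyclohexane carbons (C1′ quaternary, C2′ methylene-bearing, C3′ CHCH3).
Remark 2: in the three ligand-controlled steps (2, 6, 10) the ligand enantiomer is the one that delivers the configuration drawn; its sense is to be confirmed on a first run.
Remark 3: compound 1 is taken as commercial (otherwise one step from 1,3-dimethoxybenzene by dibromination).

Step 1
Reactants: 1 1,5-dibromo-2,4-dimethoxybenzene
Product: 4 5-bromo-2,4-dimethoxyphenol, via aryllithium 2 (not isolated), via aryl dimethyl boronate 3 (not isolated)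
Conditions: n-BuLi (1.05 equiv), THF, −78 °C; B(OMe)3, −78 °C → rt; 30% H2O2, aq NaOH, 0 °C
Reagents that add atoms: hydrogen peroxide, OO
Why: Bromine–lithium exchange on one of the two equivalent C–Br bonds, borylation and oxidative hydroxylation of the arylboronate (1,2-aryl shift from boron to oxygen) should give the phenol, while the surviving bromine marks the carbon that becomes C5–OH in the last step.

Step 2
Reactants: 4 5-bromo-2,4-dimethoxyphenol; 5 2-methyl-2-vinyloxirane (racemic)
Product: 6 (2S)-2-(5-bromo-2,4-dimethoxyphenoxy)-2-methylbut-3-en-1-ol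
Conditions: Pd2(dba)3·CHCl3 (1 mol%), DACH-phenyl Trost ligand (3 mol%), CH2Cl2, rt
Reagents that add atoms: none
Why: Palladium-catalysed asymmetric allylic alkylation of a phenol with a vinyl epoxide, run as a dynamic kinetic asymmetric transformation: the π-allylpalladium alkoxide from racemic 5 equilibrates between its faces, deprotonates 4 and directs the phenoxide to the tertiary allyl terminus, so the chiral ligand sets the tertiary ether stereocentre (S) that becomes C2 of the chromene.

Step 3
Reactants: 6 (2S)-2-(5-bromo-2,4-dimethoxyphenoxy)-2-methylbut-3-en-1-ol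
Product: 7 (2S)-2-(5-bromo-2,4-dimethoxyphenoxy)-2-methylbut-3-enal
Conditions: Dess–Martin periodinane, CH2Cl2, 0 °C → rt
Reagents that add atoms: none
Why: Dess–Martin oxidation of the primary alcohol; the α-carbon is quaternary, so the stereocentre cannot epimerise and the vinyl group cannot move into conjugation.

Step 4
Reactants: 7 (2S)-2-(5-bromo-2,4-dimethoxyphenoxy)-2-methylbut-3-enal
Product: 8 1-bromo-2,4-dimethoxy-5-{[(3S)-3-methylpent-1-en-4-yn-3-yl]oxy}benzene
Conditions: dimethyl (1-diazo-2-oxopropyl)phosphonate, K2CO3, MeOH, 0 °C → rt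
Reagents that add atoms: Ohira–Bestmann reagent, COP(=O)(OC)C(=[N+]=[N-])C(C)=O
Why: Seyferth–Gilbert homologation in the Ohira–Bestmann variant converts the aldehyde into the terminal alkyne through the diazoalkene and alkylidene carbene (1,2-H shift); the stereocentre is not involved.

Step 5
Reactants: 8 1-bromo-2,4-dimethoxy-5-{[(3S)-3-methylpent-1-en-4-yn-3-yl]oxy}benzene
Product: 9 (2S)-5-bromo-2-ethenyl-6,8-dimethoxy-2-methyl-2H-chromene
Conditions: Ph3PAuNTf2 (2 mol%), CH2Cl2, 0 °C → rt
Reagents that add atoms: none
Why: Gold(I)-catalysed intramolecular hydroarylation of the aryl propargyl ether (6-endo-dig Friedel–Crafts attack of the only free ortho carbon on the gold-activated alkyne, then protodeauration) closes the pyran ring without breaking the C–O bond at the stereocentre, so the (S) configuration should be carried into C2 of the chromene, which a thermal propargyl Claisen route would not guarantee.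

Step 6
Reactants: 9 (2S)-5-bromo-2-ethenyl-6,8-dimethoxy-2-methyl-2H-chromene; 10 3-methylcyclohex-2-en-1-one
Product: 13 (3R)-3-{2-[(2S)-5-bromo-6,8-dimethoxy-2-methyl-2H-chromen-2-yl]ethyl}-2-[(dimethylamino)methyl]-3-methylcyclohexan-1-one (C2 epimers), via alkylzirconocene chloride 11 (not isolated), via zirconium enolate 12 (not isolated)
Conditions: Cp2Zr(H)Cl (1.1 equiv), CH2Cl2, rt; then 10, CuCl/AgNTf2 (10 mol%), BINOL-derived chiral phosphoramidite (10 mol%), Et2O, rt; then CH2=NMe2+ I−, CH2Cl2, 0 °C → rt
Reagents that add atoms: Eschenmoser's salt, C=[N+](C)C.[I-]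
Why: syn-Hydrozirconation places zirconium on the terminal vinyl carbon of 9 (the cis-disubstituted C3=C4 of the chromene reacts far more slowly), the alkyl group is transmetallated to the cationic Cu(I)–phosphoramidite complex, and π-complexation, oxidative addition at the β-carbon of 10 and reductive elimination form the new C–CH2 bond and the quaternary centre; the enolate is released as zirconium enolate 12, which is C-aminomethylated by the iminium salt (Mannich reaction). The closest known reaction type is the copper-catalysed asymmetric conjugate addition of alkylzirconocenes, made in situ from terminal alkenes, to 3-methylcyclohexenone, combined with the classical trapping of a conjugate-addition enolate by Eschenmoser's salt. No ring is closed. The quaternary centre (R) is set by the chiral ligand alone, because 10 is achiral and the chromene stereocentre is remote from the reacting carbon; the aminomethyl-bearing C2 of the ketone is formed without control and is erased in step 7. The step needs 1,4- over 1,2-addition, secured by copper catalysis, and functionalisation at C2 and not at C6 of the ketone, secured because the conjugate addition generates the enolate regiospecifically and it is trapped before it can equilibrate.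

Step 7
Reactants: 13 (3R)-3-{2-[(2S)-5-bromo-6,8-dimethoxy-2-methyl-2H-chromen-2-yl]ethyl}-2-[(dimethylamino)methyl]-3-methylcyclohexan-1-one
Product: 15 (3R)-3-{2-[(2S)-5-bromo-6,8-dimethoxy-2-methyl-2H-chromen-2-yl]ethyl}-3-methyl-2-methylidenecyclohexan-1-one, via trimethylammonium iodide 14 (not isolated)
Conditions: MeI, Et2O, rt; then aq NaHCO3, CH2Cl2, rt
Reagents that add atoms: none
Why: Exhaustive N-methylation of the Mannich base and E1cB elimination of trimethylamine (Hofmann-type) should give the α-methylene ketone; the quaternary centre is untouched and the uncontrolled C2 centre disappears.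

Step 8
Reactants: 15 (3R)-3-{2-[(2S)-5-bromo-6,8-dimethoxy-2-methyl-2H-chromen-2-yl]ethyl}-3-methyl-2-methylidenecyclohexan-1-one
Product: 16 (3R)-3-{2-[(2S)-5-bromo-6,8-dimethoxy-2-methyl-2H-chromen-2-yl]ethyl}-3-methyl-2-methylidenecyclohexan-1-ol (C1 epimers)
Conditions: NaBH4, CeCl3·7H2O, MeOH, −20 °C → 0 °C
Reagents that add atoms: none
Why: Luche reduction gives 1,2-reduction of the s-cis enone; the new carbinol centre forms as a mixture and is of no consequence because it becomes sp2 in step 9.

Step 9
Reactants: 16 (3R)-3-{2-[(2S)-5-bromo-6,8-dimethoxy-2-methyl-2H-chromen-2-yl]ethyl}-3-methyl-2-methylidenecyclohexan-1-ol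
Product: 18 (2S)-5-bromo-2-{2-[(1R)-2-(chloromethyl)-1-methylcyclohex-2-en-1-yl]ethyl}-6,8-dimethoxy-2-methyl-2H-chromene, via allylic chlorosulfite 17 (not isolated)
Conditions: SOCl2, Et2O, 0 °C
Reagents that add atoms: thionyl chloride, O=S(Cl)Cl
Why: SNi′ reaction: the chlorosulfite collapses through a six-membered transition state that delivers chloride to the exocyclic CH2 with loss of SO2 and moves the double bond into the ring, so both carbinol epimers converge on one primary allylic chloride.

Step 10
Reactants: 18 (2S)-5-bromo-2-{2-[(1R)-2-(chloromethyl)-1-methylcyclohex-2-en-1-yl]ethyl}-6,8-dimethoxy-2-methyl-2H-chromene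
Product: 19 (2S)-5-bromo-2-{2-[(1R,3R)-1,3-dimethyl-2-methylidenecyclohexyl]ethyl}-6,8-dimethoxy-2-methyl-2H-chromene
Conditions: MeMgBr (1.2 equiv, slow addition), copper(I) thiophene-2-carboxylate (3 mol%), chiral phosphoramidite (3.3 mol%), CH2Cl2, −78 °C
Reagents that add atoms: methylmagnesium bromide, C[Mg]Br
Why: Copper-catalysed asymmetric allylic alkylation with a Grignard reagent (SN2′): oxidative addition of the methylcopper species at the ring CH anti to chloride and reductive elimination form the C–CH3 bond and the exocyclic methylene, and the new CH(CH3) centre (R, methyl cis to the ethylene linker) is set by the chiral ligand because the neighbouring quaternary centre carries two groups of similar size and biases the faces only weakly.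

Step 11
Reactants: 19 (2S)-5-bromo-2-{2-[(1R,3R)-1,3-dimethyl-2-methylidenecyclohexyl]ethyl}-6,8-dimethoxy-2-methyl-2H-chromene
Product: 22 metachromin B, via aryllithium 20 (not isolated), via aryl dimethyl boronate 21 (not isolated)
Conditions: n-BuLi (1.1 equiv), THF, −78 °C; B(OMe)3, −78 °C → 0 °C; 30% H2O2, aq NaOH, 0 °C
Reagents that add atoms: hydrogen peroxide, OO
Why: Bromine–lithium exchange (much faster at −78 °C than any addition to the alkenes), borylation and oxidation of the arylboronate (hydroxylation of an aryl halide via the boronate) should unmask the C5 hydroxyl without touching a stereocentre.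

Compound list
1 | 1,5-dibromo-2,4-dimethoxybenzene | COc1cc(OC)c(Br)cc1Br | starting material
2 | (5-bromo-2,4-dimethoxyphenyl)lithium | [Li]c1cc(Br)c(OC)cc1OC | intermediate
3 | dimethyl (5-bromo-2,4-dimethoxyphenyl)boronate | COB(OC)c1cc(Br)c(OC)cc1OC | intermediate
4 | 5-bromo-2,4-dimethoxyphenol | Oc1cc(Br)c(OC)cc1OC | intermediate
5 | 2-methyl-2-vinyloxirane (racemic) | CC1(CO1)C=C | starting material
6 | (2S)-2-(5-bromo-2,4-dimethoxyphenoxy)-2-methylbut-3-en-1-ol | C=C[C@@](Oc1cc(Br)c(OC)cc1OC)(C)CO | intermediate
7 | (2S)-2-(5-bromo-2,4-dimethoxyphenoxy)-2-methylbut-3-enal | C=C[C@@](Oc1cc(Br)c(OC)cc1OC)(C)C=O | intermediate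
8 | 1-bromo-2,4-dimethoxy-5-{[(3S)-3-methylpent-1-en-4-yn-3-yl]oxy}benzene | C=C[C@@](Oc1cc(Br)c(OC)cc1OC)(C)C#C | intermediate
9 | (2S)-5-bromo-2-ethenyl-6,8-dimethoxy-2-methyl-2H-chromene | C=C[C@@]1(C)C=Cc2c(Br)c(OC)cc(OC)c2O1 | intermediate
10 | 3-methylcyclohex-2-en-1-one | CC1=CC(=O)CCC1 | starting material
11 | chloro{2-[(2S)-5-bromo-6,8-dimethoxy-2-methyl-2H-chromen-2-yl]ethyl}zirconocene (Cp drawn η1) | Cl[Zr](CC[C@@]1(C)C=Cc2c(Br)c(OC)cc(OC)c2O1)(C1C=CC=C1)C1C=CC=C1 | intermediate
12 | chlorozirconocene enolate of (3R)-3-{2-[(2S)-5-bromo-6,8-dimethoxy-2-methyl-2H-chromen-2-yl]ethyl}-3-methylcyclohexanone (Cp drawn η1) | C1=C(O[Zr](Cl)(C2C=CC=C2)C2C=CC=C2)CCC[C@]1(C)CC[C@@]1(C)C=Cc2c(Br)c(OC)cc(OC)c2O1 | intermediate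
13 | (3R)-3-{2-[(2S)-5-bromo-6,8-dimethoxy-2-methyl-2H-chromen-2-yl]ethyl}-2-[(dimethylamino)methyl]-3-methylcyclohexan-1-one (C2 epimers) | CN(C)CC1C(=O)CCC[C@]1(C)CC[C@@]1(C)C=Cc2c(Br)c(OC)cc(OC)c2O1 | intermediate
14 | trimethylammonium iodide of 13 | C[N+](C)(C)CC1C(=O)CCC[C@]1(C)CC[C@@]1(C)C=Cc2c(Br)c(OC)cc(OC)c2O1.[I-] | intermediate
15 | (3R)-3-{2-[(2S)-5-bromo-6,8-dimethoxy-2-methyl-2H-chromen-2-yl]ethyl}-3-methyl-2-methylidenecyclohexan-1-one | C=C1C(=O)CCC[C@]1(C)CC[C@@]1(C)C=Cc2c(Br)c(OC)cc(OC)c2O1 | intermediate
16 | (3R)-3-{2-[(2S)-5-bromo-6,8-dimethoxy-2-methyl-2H-chromen-2-yl]ethyl}-3-methyl-2-methylidenecyclohexan-1-ol (C1 epimers) | C=C1C(O)CCC[C@]1(C)CC[C@@]1(C)C=Cc2c(Br)c(OC)cc(OC)c2O1 | intermediate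
17 | chlorosulfite of 16 | C=C1C(OS(Cl)=O)CCC[C@]1(C)CC[C@@]1(C)C=Cc2c(Br)c(OC)cc(OC)c2O1 | intermediate
18 | (2S)-5-bromo-2-{2-[(1R)-2-(chloromethyl)-1-methylcyclohex-2-en-1-yl]ethyl}-6,8-dimethoxy-2-methyl-2H-chromene | ClCC1=CCCC[C@]1(C)CC[C@@]1(C)C=Cc2c(Br)c(OC)cc(OC)c2O1 | intermediate
19 | (2S)-5-bromo-2-{2-[(1R,3R)-1,3-dimethyl-2-methylidenecyclohexyl]ethyl}-6,8-dimethoxy-2-methyl-2H-chromene | C=C1[C@H](C)CCC[C@]1(C)CC[C@@]1(C)C=Cc2c(Br)c(OC)cc(OC)c2O1 | intermediate
20 | 5-lithio derivative of 19 | C=C1[C@H](C)CCC[C@]1(C)CC[C@@]1(C)C=Cc2c([Li])c(OC)cc(OC)c2O1 | intermediate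
21 | 5-(dimethoxyboryl) derivative of 19 | C=C1[C@H](C)CCC[C@]1(C)CC[C@@]1(C)C=Cc2c(B(OC)OC)c(OC)cc(OC)c2O1 | intermediate
22 | metachromin B, (2S)-2-{2-[(1R,3R)-1,3-dimethyl-2-methylidenecyclohexyl]ethyl}-6,8-dimethoxy-2-methyl-2H-chromen-5-ol | C=C1[C@H](C)CCC[C@]1(C)CC[C@@]1(C)C=Cc2c(O)c(OC)cc(OC)c2O1 | target

Total step count: 11
Longest linear sequence: 11 steps (1 → 22; compounds 5 and 10 are commercial)

Steps most likely to fail

1. Step 6. The γ-aryloxy alkylzirconocene 11 may lose the tertiary allylic aryloxide by γ-elimination to a cyclopropane. The hindered zirconium enolate 12 may also be protonated instead of C-aminomethylated, which would forfeit the regiodefined C2 handle. The fallback sets out from 9 and changes the organometallic and the way the enolate is used. Hydroboration of the vinyl group with Et2BH should give the alkyldiethylborane F1. Boron–zinc exchange with Et2Zn should give the dialkylzinc F2. Conjugate addition of F2 to 10 under a chiral N-heterocyclic carbene–copper catalyst, with trapping of the zinc enolate by TMSOTf, should give the trimethylsilyl enol ether F3. A Mukaiyama–Mannich reaction of F3 with Eschenmoser's salt comes back to the route at 13.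

2. Step 10. The ligand may fail to override the facial bias of the adjacent quaternary centre at the ring CH, or direct SN2 methylation at the CH2Cl carbon may compete. The fallback sets out from 15 and brings in hydride last instead of methyl. Addition of MeMgBr/CeCl3 to the ketone should give the tertiary allylic alcohol F4 as an epimer mixture. LiHMDS and methyl chloroformate should convert it into the tertiary methyl carbonate F5. Palladium-catalysed asymmetric hydrogenolysis (Pd2(dba)3·CHCl3, MeO-MOP, HCO2H, 1,8-bis(dimethylamino)naphthalene, dioxane, rt) then delivers hydride to the more substituted allyl terminus. The two π-allyl faces interconvert through the η1 form at the CH2 terminus, so the ligand and not the carbinol configuration decides the new centre. The fallback comes back to the route at 19.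

3. Step 9. The HCl set free may ionise the tertiary allylic ether of the chromene with loss of the C2 configuration, or chloride may be delivered without transposition (SNi instead of SNi′). The fallback sets out from 16 and separates transposition from chlorination. A perrhenate-catalysed 1,3-transposition of the allylic alcohol (Ph3SiOReO3 cat., Et2O, 0 °C), a [3,3] shift of the perrhenate ester towards the more substituted alkene, should give the primary allylic alcohol F6. Corey–Kim chlorination (NCS, Me2S, CH2Cl2, −20 °C → 0 °C), which does not transpose primary allylic alcohols, comes back to the route at 18.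

Further compounds
F1 | step 6 | diethyl{2-[(2S)-5-bromo-6,8-dimethoxy-2-methyl-2H-chromen-2-yl]ethyl}borane | CCB(CC)CC[C@@]1(C)C=Cc2c(Br)c(OC)cc(OC)c2O1
F2 | step 6 | bis{2-[(2S)-5-bromo-6,8-dimethoxy-2-methyl-2H-chromen-2-yl]ethyl}zinc | [Zn](CC[C@@]1(C)C=Cc2c(Br)c(OC)cc(OC)c2O1)CC[C@@]1(C)C=Cc2c(Br)c(OC)cc(OC)c2O1
F3 | step 6 | {[(3R)-3-{2-[(2S)-5-bromo-6,8-dimethoxy-2-methyl-2H-chromen-2-yl]ethyl}-3-methylcyclohex-1-en-1-yl]oxy}trimethylsilane | C1=C(O[Si](C)(C)C)CCC[C@]1(C)CC[C@@]1(C)C=Cc2c(Br)c(OC)cc(OC)c2O1
F4 | step 10 | (3R)-3-{2-[(2S)-5-bromo-6,8-dimethoxy-2-methyl-2H-chromen-2-yl]ethyl}-1,3-dimethyl-2-methylidenecyclohexan-1-ol (C1 epimers) | C=C1C(C)(O)CCC[C@]1(C)CC[C@@]1(C)C=Cc2c(Br)c(OC)cc(OC)c2O1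
F5 | step 10 | methyl carbonate of F4 | C=C1C(C)(OC(=O)OC)CCC[C@]1(C)CC[C@@]1(C)C=Cc2c(Br)c(OC)cc(OC)c2O1
F6 | step 9 | [(6R)-6-{2-[(2S)-5-bromo-6,8-dimethoxy-2-methyl-2H-chromen-2-yl]ethyl}-6-methylcyclohex-1-en-1-yl]methanol | OCC1=CCCC[C@]1(C)CC[C@@]1(C)C=Cc2c(Br)c(OC)cc(OC)c2O1
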